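**Plan**

- Retrosynthesis (oxolane numbered O1, C2 aryl, C3 with arm C9, C4 with arm C7', C5): the C9 carbinol goes back to a carboxylic acid, the C7'–H bond to the benzylic C–O bond of a γ-aryl lactone, and the C7'–aryl bond to a lactone acetal plus 1,2-dimethoxybenzene; C2–C3 and C4–C5 are then cut together.
- Enabling feature: C2–O1–C5 is a carbonyl ylide (aldehyde carbon, oxygen, CH2), and C3–C4 with its two cis one-carbon arms is the C=C of a butenolide in which C9 is the lactone carbonyl and C7' the acetal carbon.
- Forward: the menthyl acetal butenolide (from furfural and (−)-menthol) and an α-chloro silylmethyl ether (from 3,4,5-trimethoxybenzaldehyde) are made in parallel. Their (3+2) union closes the oxolane, the only ring of the target, cis-fused to a temporary lactone. The lactone is then taken apart by arylation at C7', hydrogenolysis of C7'–O and reduction of C9.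
- Stereochemistry: the 5R acetal carbon (from (−)-menthol, fixed by crystallisation) sends the ylide to the opposite face and sets C4; suprafacial addition to the ring alkene sets C3 cis to C4; the exo aryl group sets C2 trans to C3. The acetal centre is erased in steps 5 and 6.

Key step: step 4

Remark: menthyl means (1R,2S,5R)-5-methyl-2-(propan-2-yl)cyclohexyl unless stated otherwise. Bicyclic lactones are numbered as furo[3,4-c]furan-1-ones: C1 carbonyl (C9 of the target), O2, C3 (C7'), C3a (C4), C4 (C5), O5 (O1), C6 (C2), C6a (C3).

**Step 1**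
Reactants: 1 furfural
Product: 3 5-hydroxyfuran-2(5H)-one, via furfural endoperoxide 2 (not isolated)
Conditions: O2, hν (visible), methylene blue (cat.), MeOH, rt
Reagents that add atoms: dioxygen, O=O
Why: Dye-sensitised singlet-oxygen [4+2] photo-oxygenation of the furan gives the endoperoxide, whose formyl carbon is lost to methanol as methyl formate, leaving the pseudo-acid; its lactol centre is labile and needs no control.

**Step 2**
Reactants: 3 5-hydroxyfuran-2(5H)-one; 4 (−)-menthol
Product: 5 (5R)-5-(menthyloxy)furan-2(5H)-one
Conditions: p-TsOH (cat.), toluene, reflux with azeotropic removal of water; crystallise from hexane at −20 °C; mother liquor re-equilibrated with p-TsOH (cat.) and crystallised again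
Reagents that add atoms: none
Why: Acid-catalysed acetalisation of the pseudo-acid gives both acetal epimers, and because the acetal centre equilibrates under acid while the 5R epimer is the crystalline one, crystallisation-driven epimer interconversion should funnel the material into 5.

**Step 3**
Reactants: 6 3,4,5-trimethoxybenzaldehyde; 7 (trimethylsilyl)methanol
Product: 8 {[chloro(3,4,5-trimethoxyphenyl)methoxy]methyl}(trimethyl)silane (racemic)
Conditions: Me3SiCl (2.2 equiv), CH2Cl2, 0 °C → rt, under argon; volatiles removed in vacuo, crude product used at once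
Reagents that add atoms: chlorotrimethylsilane, C[Si](C)(C)Cl
Why: α-Chloro ether formation from an aldehyde, an alcohol and a chlorosilane (hemiacetal formation, then exchange of the hemiacetal OH for chloride, driven by formation of the disiloxane); the new centre is racemic and becomes planar in the ylide.

**Step 4**
Reactants: 8 {[chloro(3,4,5-trimethoxyphenyl)methoxy]methyl}(trimethyl)silane; 5 (5R)-5-(menthyloxy)furan-2(5H)-one
Product: 10 (3R,3aS,6R,6aR)-3-(menthyloxy)-6-(3,4,5-trimethoxyphenyl)tetrahydro-1H,3H-furo[3,4-c]furan-1-one, via carbonyl ylide 9 (not isolated)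
Conditions: CsF (3 equiv, dried), MeCN, rt; 8 (1.5 equiv) added slowly to 5 and CsF
Reagents that add atoms: none
Why: Fluoride attacks silicon of 8, and 1,3-elimination of Me3SiF and chloride gives the non-stabilised carbonyl ylide 9, which adds across C3=C4 of 5 in a concerted, suprafacial (3+2) cycloaddition governed by the ylide HOMO and the enoate LUMO. The closest known reactions are the CsF-induced generation of such ylides from α-chloroalkyl silylmethyl ethers with capture by acrylates, fumarates and maleates, and the anti-selective cycloadditions of nitrile oxides, diazoalkanes and azomethine ylides to 5-alkoxyfuran-2(5H)-ones. The oxolane closes in the cycloaddition itself: C6–C6a and C3a–C4 (C2–C3 and C4–C5 of the target) form on one face of the cis ring alkene, so the new ring is necessarily cis-fused to the lactone. C3a is set by approach anti to the menthyloxy group on the neighbouring acetal carbon, C6a by the suprafacial addition, and C6 by the exo transition state in which the aryl group of the E-ylide points away from the lactone ring. The step needs regio-, face- and exo-selectivity: polarity matching secures the first (the unsubstituted, carbanion-like CH2 terminus bonds to the electrophilic β-carbon and the aryl-stabilised oxocarbenium terminus to the α-carbon), the bulky acetal substituent the second, and steric avoidance of the lactone ring together with the greater stability of the exo adduct the third.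

**Step 5**
Reactants: 10 the cycloadduct; 11 1,2-dimethoxybenzene
Product: 12 (3R,3aS,6R,6aR)-3-(3,4-dimethoxyphenyl)-6-(3,4,5-trimethoxyphenyl)tetrahydro-1H,3H-furo[3,4-c]furan-1-one
Conditions: SnCl4 (20 mol %), 1,2-dimethoxybenzene (4 equiv), CH2Cl2, −40 → 0 °C; aq. NaHCO3
Reagents that add atoms: none
Why: Friedel–Crafts alkylation by a lactone acetal, in which SnCl4 ionises the exocyclic C3–O bond and the acyloxocarbenium ion is taken by the arene para to a methoxy group from the convex face of the cis-fused bicycle, so the aryl group should be exo (3R); this centre is erased in step 6 and the ring-fusion centres stay locked cis.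

**Step 6**
Reactants: 12 the diaryl furofuranone
Product: 13 (2R,3R,4S)-4-[(3,4-dimethoxyphenyl)methyl]-2-(3,4,5-trimethoxyphenyl)oxolane-3-carboxylic acid
Conditions: H2 (1 atm), 10% Pd/C, EtOAc, rt; reaction stopped when 12 is consumed
Reagents that add atoms: none
Why: Catalytic hydrogenolysis of the benzylic C–O bond of a γ-aryl lactone, in which the acyloxy group on the 3,4-dimethoxybenzylic carbon should be cleaved on Pd much faster than the alkoxy group on the trimethoxybenzylic C2 of the oxolane; no stereocentre is formed and the three oxolane centres are not touched.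

**Step 7**
Reactants: 13 the oxolane carboxylic acid
Product: 14 [(2R,3S,4S)-4-[(3,4-dimethoxyphenyl)methyl]-2-(3,4,5-trimethoxyphenyl)oxolan-3-yl]methanol (target)
Conditions: LiAlH4 (2.5 equiv), THF, 0 °C → rt; H2O, 15% aq. NaOH, H2O
Reagents that add atoms: none
Why: LiAlH4 reduction of the carboxylic acid to the primary alcohol through the lithium carboxylate, which is not enolised, so C3 stays cis to C4; the basic work-up avoids the acid to which the electron-rich benzylic ether at C2 is sensitive.

**Compound list**

1 | furfural (furan-2-carbaldehyde) | O=Cc1ccco1 | starting material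
2 | furfural endoperoxide, 2,3,7-trioxabicyclo[2.2.1]hept-5-ene-1-carbaldehyde (racemic) | O=CC12OOC(C=C1)O2 | intermediate
3 | 5-hydroxyfuran-2(5H)-one (racemic, lactol centre labile) | O=C1C=CC(O)O1 | intermediate
4 | (−)-menthol, (1R,2S,5R)-5-methyl-2-(propan-2-yl)cyclohexan-1-ol | CC(C)[C@@H]1CC[C@@H](C)C[C@H]1O | starting material
5 | (5R)-5-{[(1R,2S,5R)-5-methyl-2-(propan-2-yl)cyclohexyl]oxy}furan-2(5H)-one | O=C1C=C[C@H](O[C@@H]2C[C@H](C)CC[C@H]2C(C)C)O1 | intermediate
6 | 3,4,5-trimethoxybenzaldehyde | COc1cc(C=O)cc(OC)c1OC | starting material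
7 | (trimethylsilyl)methanol | C[Si](C)(C)CO | starting material
8 | {[chloro(3,4,5-trimethoxyphenyl)methoxy]methyl}(trimethyl)silane (racemic) | COc1cc(C(Cl)OC[Si](C)(C)C)cc(OC)c1OC | intermediate
9 | carbonyl ylide, methylidene[(3,4,5-trimethoxyphenyl)methylidene]oxonium ylide | COc1cc(C=[O+][CH2-])cc(OC)c1OC | intermediate
10 | (3R,3aS,6R,6aR)-3-{[(1R,2S,5R)-5-methyl-2-(propan-2-yl)cyclohexyl]oxy}-6-(3,4,5-trimethoxyphenyl)tetrahydro-1H,3H-furo[3,4-c]furan-1-one (cis-fused, aryl exo, menthyloxy anti to the oxolane) | O=C1O[C@@H](O[C@@H]3C[C@H](C)CC[C@H]3C(C)C)[C@@H]2CO[C@@H](c3cc(OC)c(OC)c(OC)c3)[C@H]12 | intermediate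
11 | 1,2-dimethoxybenzene | COc1ccccc1OC | starting material
12 | (3R,3aS,6R,6aR)-3-(3,4-dimethoxyphenyl)-6-(3,4,5-trimethoxyphenyl)tetrahydro-1H,3H-furo[3,4-c]furan-1-one | O=C1O[C@@H](c3ccc(OC)c(OC)c3)[C@@H]2CO[C@@H](c3cc(OC)c(OC)c(OC)c3)[C@H]12 | intermediate
13 | (2R,3R,4S)-4-[(3,4-dimethoxyphenyl)methyl]-2-(3,4,5-trimethoxyphenyl)oxolane-3-carboxylic acid | COc1ccc(C[C@@H]2CO[C@@H](c3cc(OC)c(OC)c(OC)c3)[C@@H]2C(=O)O)cc1OC | intermediate
14 | [(2R,3S,4S)-4-[(3,4-dimethoxyphenyl)methyl]-2-(3,4,5-trimethoxyphenyl)oxolan-3-yl]methanol | COc1ccc(C[C@@H]2CO[C@@H](c3cc(OC)c(OC)c(OC)c3)[C@@H]2CO)cc1OC | target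

**Step count and risks**

Total step count: 7. Longest linear sequence: 6 steps (1, 2, 4, 5, 6, 7, from furfural); step 3 is a one-step side branch.

Steps most likely to fail:

1. Step 4. The ylide may add with the reverse orientation or through the endo mode, so that regioisomeric or C6-epimeric adducts form. It may also be used up by self-condensation or by reaction with liberated aldehyde before it meets the hindered, γ-alkoxy-substituted butenolide.
   Fallback: this uses known chemistry, gives up the cycloaddition and closes the oxolane by benzylic ether formation. It sets out from lactol 3 and aldehyde 6 and rejoins the route at target 14. Acetalisation of 3 with (+)-menthol under the conditions of step 2 should give (5S)-5-{[(1S,2R,5S)-5-methyl-2-(propan-2-yl)cyclohexyl]oxy}furan-2(5H)-one F1. The enantiomeric acetal is needed because here the benzyl arm, not the oxolane CH2, is delivered anti to the acetal. 3,4-Dimethoxybenzaldehyde and propane-1,3-dithiol (BF3·OEt2, CH2Cl2) give 2-(3,4-dimethoxyphenyl)-1,3-dithiane F2. Its lithio derivative (n-BuLi, THF, −78 °C) should add to F1 in conjugate fashion anti to the menthyloxy group to give the dithianyl lactone F3. Raney Ni in EtOH removes sulfur to give the 4-benzyl lactone F4. LiN(iPr)2 (THF, −78 °C) followed by 6 gives the aldol adduct F5, trans to the benzyl group; its carbinol centre is of no consequence. LiAlH4 reduces the lactone carbonyl and the acetal carbon to the triol F6. Catalytic camphorsulfonic acid in CH2Cl2 at 0 °C then ionises the benzylic carbinol, and the primary hydroxyl on the benzyl-bearing carbon closes the oxolane; the 2,3-trans isomer 14 is expected as the thermodynamically favoured product.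

2. Step 5. The Lewis acid may ionise the trimethoxybenzylic C6–O5 bond of the oxolane in competition with the deactivated lactone acetal, leading to ring opening, arylation or epimerisation at C6. Alternatively the acetal may not ionise at temperatures that spare the oxolane.
   Fallback: it sets out from 10 and rejoins the route at acid 13. Hydrolysis of the menthyl acetal (1 M HCl, dioxane, 60 °C) should give the lactol (3aS,6R,6aR)-3-hydroxy-6-(3,4,5-trimethoxyphenyl)tetrahydro-1H,3H-furo[3,4-c]furan-1-one F7, in which the ring fusion stays closed and cis. Addition of 3,4-(MeO)2C6H3MgBr (2.5 equiv, THF, −40 → 0 °C; the first equivalent forms the magnesium carboxylate of the open aldehyde form, the second adds to the aldehyde) and acidification should give lactone 12 together with its C3 epimer (3S,3aS,6R,6aR)-3-(3,4-dimethoxyphenyl)-6-(3,4,5-trimethoxyphenyl)tetrahydro-1H,3H-furo[3,4-c]furan-1-one F8. The mixture is taken through step 6, where both epimers converge on 13.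

3. Step 6. Hydrogenolysis may go on to cleave the second benzylic C–O bond (C2–O1 of the oxolane), or the hindered secondary benzylic lactone may react too slowly on the metal surface.
   Fallback: it sets out from 12 and rejoins the route at 13, and makes no new compound (F0). Ionic hydrogenation with Et3SiH (1.5 equiv) and CF3CO2H (5 equiv) in CH2Cl2 at −20 → 0 °C replaces the surface reaction by a carbocation pathway: the lactone C–O bond ionises to the 3,4-dimethoxybenzylic cation, which the silane reduces. Selectivity then rests on the greater stability of that cation (para-methoxy conjugation) over the trimethoxybenzylic one at C2, not on adsorption. Reaction time and acid strength are kept low because the C2 ether can ionise under acid.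

**Further compounds**

F1 | step 4 | (5S)-5-{[(1S,2R,5S)-5-methyl-2-(propan-2-yl)cyclohexyl]oxy}furan-2(5H)-one | O=C1C=C[C@@H](O[C@H]2C[C@@H](C)CC[C@@H]2C(C)C)O1
F2 | step 4 | 2-(3,4-dimethoxyphenyl)-1,3-dithiane | COc1ccc(C2SCCCS2)cc1OC
F3 | step 4 | (4S,5S)-4-[2-(3,4-dimethoxyphenyl)-1,3-dithian-2-yl]-5-{[(1S,2R,5S)-5-methyl-2-(propan-2-yl)cyclohexyl]oxy}oxolan-2-one | O=C1C[C@H](C2(SCCCS2)c2ccc(OC)c(OC)c2)[C@@H](O[C@H]2C[C@@H](C)CC[C@@H]2C(C)C)O1
F4 | step 4 | (4S,5S)-4-[(3,4-dimethoxyphenyl)methyl]-5-{[(1S,2R,5S)-5-methyl-2-(propan-2-yl)cyclohexyl]oxy}oxolan-2-one | O=C1C[C@H](Cc2ccc(OC)c(OC)c2)[C@@H](O[C@H]2C[C@@H](C)CC[C@@H]2C(C)C)O1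
F5 | step 4 | (3R,4S,5S)-4-[(3,4-dimethoxyphenyl)methyl]-3-[hydroxy(3,4,5-trimethoxyphenyl)methyl]-5-{[(1S,2R,5S)-5-methyl-2-(propan-2-yl)cyclohexyl]oxy}oxolan-2-one (both carbinol epimers) | O=C1[C@@H](C(O)c2cc(OC)c(OC)c(OC)c2)[C@H](Cc2ccc(OC)c(OC)c2)[C@@H](O[C@H]2C[C@@H](C)CC[C@@H]2C(C)C)O1
F6 | step 4 | (2S,3S)-2-[(3,4-dimethoxyphenyl)methyl]-3-[hydroxy(3,4,5-trimethoxyphenyl)methyl]butane-1,4-diol (both carbinol epimers) | OC[C@@H](C(O)c1cc(OC)c(OC)c(OC)c1)[C@H](Cc1ccc(OC)c(OC)c1)CO
F7 | step 5 | (3aS,6R,6aR)-3-hydroxy-6-(3,4,5-trimethoxyphenyl)tetrahydro-1H,3H-furo[3,4-c]furan-1-one (both anomers) | O=C1OC(O)[C@@H]2CO[C@@H](c3cc(OC)c(OC)c(OC)c3)[C@H]12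
F8 | step 5 | (3S,3aS,6R,6aR)-3-(3,4-dimethoxyphenyl)-6-(3,4,5-trimethoxyphenyl)tetrahydro-1H,3H-furo[3,4-c]furan-1-one | O=C1O[C@H](c3ccc(OC)c(OC)c3)[C@@H]2CO[C@@H](c3cc(OC)c(OC)c(OC)c3)[C@H]12
F0 | step 6 | none | none
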